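Numbering: ring A is the diol ring (C1 = C(CH3)OH, C2 = CHOH, C3 carries the CH2 link, C4 carries isopropenyl). Ring B is the bromohydrin ring (C1′ = C(CH3)OH, C2′ = CHBr, C4′ is bound to the alkene carbon C8). Cuts, in order: C2–OH back to C2=O; the C8–C4′ bond, giving vinyl bromide 8 and carboxylic acid 14; in ring A the C3–CH2 bond (enolate allylation) and the C1–O bond (oxirane); in ring B the C1′–CH3 bond (Grignard) and the C2′–Br bond (enol ether bromination).
Forward: both six-membered rings are bought. Ring A is dressed on (S)-carvone (steps 1–4) and ring B on tert-butyl 4-oxocyclohexanecarboxylate (steps 5–8). The unprotected halves are joined in step 9, and step 10 adjusts one oxidation level.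
Enabling feature: C4′ is the only stereocentre of ring B without a heteroatom, and it lies 1,3 to C2′–Br and 1,4 to C1′(CH3)(OH). In the chair with Br and CH3 equatorial, the target also carries its alkenyl group equatorial. A planar C4′ radical can therefore come from either C4′ epimer and should be refilled from the equatorial side.
A carboxyl group at C4′ thus serves three times. It is the temporary stereocentre created by desymmetrisation, the anchor that relays C4′→C2′→C1′, and the traceless radical precursor lost as CO2. After its loss, C1′ and C2′ relay back to C4′.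
Stereochemistry: ring A derives from the single bought centre of (S)-carvone (C4→C3→C1→C2, all substrate control). Ring B derives from one reagent-controlled enantiotopic deprotonation.

Key step: step 9

Assumption: lithium (R,R)-bis(1-phenylethyl)amide is taken to discriminate the enantiotopic α-hydrogens of 9 in the sense known for 4-tert-butylcyclohexanone (S enol ether); should the sense be opposite, the (S,S)-amide is used.

Step 1
Reactants: 1 (S)-(+)-carvone; 2 2,3-dibromopropene
Product: 4 (5S,6R)-6-(2-bromoprop-2-en-1-yl)-2-methyl-5-(prop-1-en-2-yl)cyclohex-2-en-1-one (side chain trans to isopropenyl), via lithium dienolate 3 (not isolated)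
Conditions: LDA, THF, −78 °C; then 2, −78 to −20 °C
Reagents that add atoms: 2,3-dibromopropene (2), C=C(Br)CBr
Why: Kinetic α′-deprotonation gives the cross-conjugated dienolate 3, which is alkylated (enolate alkylation, SN2) by the allylic end of 2 on the face opposite the adjacent isopropenyl group, setting C3 trans to C4 while the vinylic C–Br bond stays inert.

Step 2
Reactants: 4 (5S,6R)-6-(2-bromoallyl)carvone
Product: 5 (1S,3R,4S,6S)-3-(2-bromoprop-2-en-1-yl)-1-methyl-4-(prop-1-en-2-yl)-7-oxabicyclo[4.1.0]heptan-2-one (oxirane O trans to isopropenyl)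
Conditions: 30% H2O2, cat. NaOH, MeOH, 0 °C
Reagents that add atoms: hydrogen peroxide, OO
Why: Weitz–Scheffer nucleophilic epoxidation touches only the electron-poor enone C=C, and hydroperoxide adds axially to the β-carbon anti to the isopropenyl group as in carvone itself, so the future equatorial C1–O bond is set trans to isopropenyl.

Step 3
Reactants: 5 epoxy ketone
Product: 7 (1S,2R,3R,4S)-3-(2-bromoprop-2-en-1-yl)-1-methyl-4-(prop-1-en-2-yl)cyclohexane-1,2-diol (any C2 epimer is carried along), via cis-epoxy alcohol 6 (not isolated)
Conditions: LiAlH4, THF, 0 °C to rt; aq. NaOH work-up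
Reagents that add atoms: none
Why: Carbonyl reduction anti to the oxirane oxygen gives the cis-epoxy alkoxide 6, which cannot deliver hydride internally, so external SN2 hydride opening should take place at the secondary oxirane carbon C6 and keep the tertiary C1–O bond; the C2 configuration is irrelevant because step 4 erases it.

Step 4
Reactants: 7 diol
Product: 8 (2S,5S,6R)-6-(2-bromoprop-2-en-1-yl)-2-hydroxy-2-methyl-5-(prop-1-en-2-yl)cyclohexan-1-one
Conditions: Dess–Martin periodinane, CH2Cl2, 0 °C to rt
Reagents that add atoms: none
Why: Dess–Martin oxidation acts only on the secondary carbinol (the tertiary one cannot react), merges both C2 epimers into one α-hydroxy ketone and provides the oxidation level wanted at C2 for the coupling.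

Step 5
Reactants: 9 tert-butyl 4-oxocyclohexane-1-carboxylate
Product: 11 tert-butyl (S)-4-(trimethylsilyloxy)cyclohex-3-ene-1-carboxylate, via lithium enolate 10 (not isolated)
Conditions: (R,R)-bis(1-phenylethyl)amine, n-BuLi, LiCl, THF, −78 °C; TMSCl (internal quench), then 9, −100 to −78 °C
Reagents that add atoms: chlorotrimethylsilane, C[Si](C)(C)Cl
Why: Enantioselective deprotonation with a C2-symmetric chiral lithium amide removes one of the two enantiotopic axial α-hydrogens of the prochiral ketone and so makes the ester-bearing C4′ a stereocentre, the ketone α-CH being more acidic and more accessible than the ester α-CH.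

Step 6
Reactants: 11 silyl enol ether
Product: 12 tert-butyl (1S,3R)-3-bromo-4-oxocyclohexane-1-carboxylate (Br axial, trans to the ester)
Conditions: NBS, THF, −78 °C; cold aq. NaHCO3 work-up, used without chromatography
Reagents that add atoms: N-bromosuccinimide, O=C1CCC(=O)N1Br
Why: In this electrophilic bromination of a silyl enol ether the enol ether fixes the position, and stereoelectronically preferred axial attack on the half-chair with the ester equatorial places Br at C2′ trans to the ester under kinetic control.

Step 7
Reactants: 12 α-bromo ketone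
Product: 13 tert-butyl (1S,3R,4S)-3-bromo-4-hydroxy-4-methylcyclohexane-1-carboxylate (OH cis to Br, CH3 trans to Br)
Conditions: MeMgBr, Et2O–CH2Cl2, −78 °C; quench at −78 °C with aq. NH4Cl
Reagents that add atoms: methylmagnesium bromide, C[Mg]Br
Why: Grignard 1,2-addition under polar Felkin–Anh control brings methyl in antiperiplanar to the axial C–Br bond (an axial attack), which sets C1′ with OH cis to Br; the cold quench forestalls semipinacol migration in the magnesium alkoxide, and the tert-butyl ester is too hindered to react.

Step 8
Reactants: 13 bromohydrin ester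
Product: 14 (1S,3R,4S)-3-bromo-4-hydroxy-4-methylcyclohexane-1-carboxylic acid
Conditions: TFA, CH2Cl2, 0 °C
Reagents that add atoms: none
Why: Acidolysis of the tert-butyl ester (loss of isobutene) avoids base, which could trigger ring contraction of the cis-bromohydrin, and the adjacent electron-withdrawing C–Br bond retards ionisation of the tertiary carbinol.

Step 9
Reactants: 8 vinyl bromide (α-hydroxy ketone); 14 carboxylic acid (slight excess)
Product: 15 (2S,5S,6R)-6-{2-[(1R,3R,4S)-3-bromo-4-hydroxy-4-methylcyclohexyl]prop-2-en-1-yl}-2-hydroxy-2-methyl-5-(prop-1-en-2-yl)cyclohexan-1-one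
Conditions: cat. Ir[dF(CF3)ppy]2(dtbbpy)PF6, cat. NiCl2·glyme, cat. dtbbpy, Cs2CO3, DMSO, blue LEDs, rt
Reagents that add atoms: none
Why: The carboxylate of 14 is oxidised by the excited Ir(III) photocatalyst and loses CO2 to give the planar secondary C4′ radical, while Ni(0) inserts into the C(sp2)–Br bond of 8; radical capture gives an alkyl(alkenyl)Ni(III) species that reductively eliminates the C8–C4′ bond, and Ir(II) returns Ni(I) to Ni(0). The closest known reaction type is the metallaphotoredox decarboxylative C(sp3)–C(sp2) cross-coupling of aliphatic carboxylic acids with vinyl halides, and no ring is closed. The one new stereocentre, C4′, is controlled by the ring B chair: with CH3 and Br equatorial and only OH axial (on the face away from the axial C4′ site), the bulky, reversibly bound nickel fragment should sit and eliminate equatorially, so the alkenyl group ends cis to Br and OH whatever the configuration of the lost carboxyl group. The step needs nickel to choose the vinylic C–Br bond over the C2′–Br bond, which is secured because that alkyl bromide is secondary, equatorial, flanked by the fully substituted C1′ and not engaged without a halogen-atom abstractor. The ketone level at C2 of 8 removes the one hydroxyl that could chelate the alkenylnickel and close a five-membered cyclic enol ether by C–O coupling. The tertiary alcohols and both 1,1-disubstituted alkenes are inert to a nucleophilic secondary radical.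

Step 10
Reactants: 15 coupled α-hydroxy ketone
Product: 16 (1S,2S,3R,4S)-3-{2-[(1R,3R,4S)-3-bromo-4-hydroxy-4-methylcyclohexyl]prop-2-en-1-yl}-1-methyl-4-(prop-1-en-2-yl)cyclohexane-1,2-diol (target)
Conditions: NaBH4, MeOH, −20 to 0 °C
Reagents that add atoms: none
Why: In this borohydride carbonyl reduction the axial C1 methyl group blocks one face, so hydride attacks axially from the other and gives the equatorial C2–OH trans to both the C1–OH and the C3 side chain, leaving the secondary bromide and the alkenes untouched.

Compound list
1 | (S)-(+)-carvone | C1[C@@H](C(=C)C)CC=C(C)C1=O | starting material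
2 | 2,3-dibromopropene | C=C(Br)CBr | starting material
3 | lithium cross-conjugated dienolate of carvone | [Li+].[O-]C1=C[C@@H](C(=C)C)CC=C1C | intermediate
4 | (5S,6R)-6-(2-bromoallyl)carvone | C=C(Br)C[C@@H]1[C@@H](C(=C)C)CC=C(C)C1=O | intermediate
5 | (1S,3R,4S,6S)-epoxy ketone, oxirane trans to isopropenyl | C=C(Br)C[C@@H]1[C@@H](C(=C)C)C[C@@H]2O[C@]2(C)C1=O | intermediate
6 | cis-epoxy alcohol (OH and oxirane O on the same face; formed as its aluminium alkoxide, drawn as the alcohol) | C=C(Br)C[C@@H]1[C@@H](C(=C)C)C[C@@H]2O[C@]2(C)[C@@H]1O | intermediate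
7 | (1S,2R,3R,4S)-3-(2-bromoallyl)-1-methyl-4-isopropenylcyclohexane-1,2-diol | C=C(Br)C[C@@H]1[C@@H](C(=C)C)CC[C@](C)(O)[C@@H]1O | intermediate
8 | (2S,5S,6R)-6-(2-bromoallyl)-2-hydroxy-2-methyl-5-isopropenylcyclohexanone | C=C(Br)C[C@@H]1[C@@H](C(=C)C)CC[C@](C)(O)C1=O | intermediate
9 | tert-butyl 4-oxocyclohexane-1-carboxylate | CC(C)(C)OC(=O)C1CCC(=O)CC1 | starting material
10 | lithium enolate of 9, (S) at the ester-bearing carbon | [Li+].CC(C)(C)OC(=O)[C@H]1CCC([O-])=CC1 | intermediate
11 | tert-butyl (S)-4-(trimethylsilyloxy)cyclohex-3-ene-1-carboxylate | CC(C)(C)OC(=O)[C@H]1CCC(O[Si](C)(C)C)=CC1 | intermediate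
12 | tert-butyl (1S,3R)-3-bromo-4-oxocyclohexane-1-carboxylate | CC(C)(C)OC(=O)[C@H]1CCC(=O)[C@H](Br)C1 | intermediate
13 | tert-butyl (1S,3R,4S)-3-bromo-4-hydroxy-4-methylcyclohexane-1-carboxylate | CC(C)(C)OC(=O)[C@H]1CC[C@](C)(O)[C@H](Br)C1 | intermediate
14 | (1S,3R,4S)-3-bromo-4-hydroxy-4-methylcyclohexane-1-carboxylic acid | OC(=O)[C@H]1CC[C@](C)(O)[C@H](Br)C1 | intermediate
15 | coupled α-hydroxy ketone | C=C(C[C@@H]1[C@@H](C(=C)C)CC[C@](C)(O)C1=O)[C@@H]1CC[C@](C)(O)[C@H](Br)C1 | intermediate
16 | CNP0422107.2 | C=C(C[C@@H]1[C@@H](C(=C)C)CC[C@](C)(O)[C@H]1O)[C@@H]1CC[C@](C)(O)[C@H](Br)C1 | target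

Total step count: 10. Longest linear sequence: 6 (steps 1–4, 9, 10, or equally steps 5–8, 9, 10).

Steps most likely to fail

Step 9. Three things may go wrong. The planar C4′ radical may be captured from both faces, because the chair bias of ring B is only moderate. Decarboxylation of an unstabilised secondary carboxylate may be slow compared with homocoupling or reduction of the hindered vinyl bromide. Halogen abstraction at C2′–Br may intervene. The fallback replaces the radical union by a stereospecific polar one and moves the C4′ problem to a small fragment.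
- It sets out from 14 and 8 and returns at 16.
- Acid 14 is esterified with N-hydroxyphthalimide (DIC, DMAP) to the redox-active ester F1.
- Irradiation with bis(catecholato)diboron in DMAc, followed by pinacol and Et3N, gives the pinacol boronic ester F2. Its all-equatorial epimer is separated at this stage.
- TESOTf and 2,6-lutidine give the silyl ether F3.
- Ketone 8 is reduced with NaBH4 to the trans-diol F4 and silylated (TESOTf, 2,6-lutidine) to the bis-silyl ether F5.
- Bromine–lithium exchange on F5 (t-BuLi, −78 °C), addition of F3, then I2 and NaOMe effect a Zweifel olefination (stereoretentive 1,2-metallate shift, then anti elimination). This gives the tris-silyl ether F6.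
- HF·pyridine converts F6 into 16.

Step 3. Hydride opening at C6 runs against the trans-diaxial (Fürst–Plattner) preference. With both the C3 and C4 substituents anchoring the half-chair, the opening may stall or drift to the tertiary C1. It may also need temperatures at which the vinylic bromide is reduced. The fallback changes the order of events, so that the oxirane is opened while only the isopropenyl group biases the ring.
- It sets out from 1 and returns at 8.
- Carvone 1 is epoxidised (H2O2, NaOH) to carvone oxide F7.
- LiAlH4 reduces F7 to the 1,2-diol F8.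
- Dess–Martin oxidation gives the α-hydroxy ketone F9.
- The alkoxide–enolate dianion of F9 (LDA, 2.2 equiv) is alkylated with 2 at the only enolisable α-carbon, trans to the isopropenyl group, to give 8.

Step 5. Discrimination between the enantiotopic α-hydrogens may be insufficient, or deprotonation next to the ester may compete. Either would pass on to 16 as a ring B diastereomer. The fallback adds a classical resolution to the kinetic selection. It sets out from 14 and returns at 14. Scalemic 14 is crystallised as its 1-phenylethylammonium salt F10, using whichever amine enantiomer leads to the less soluble salt of the (1S,3R,4S) acid, until the rotation is constant, and the acid is released with dilute HCl.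

Further compounds
F1 | step 9 | 1,3-dioxoisoindolin-2-yl (1S,3R,4S)-3-bromo-4-hydroxy-4-methylcyclohexane-1-carboxylate | O=C(ON1C(=O)c2ccccc2C1=O)[C@H]1CC[C@](C)(O)[C@H](Br)C1
F2 | step 9 | 2-[(1R,3R,4S)-3-bromo-4-hydroxy-4-methylcyclohexyl]-4,4,5,5-tetramethyl-1,3,2-dioxaborolane (B, Br and CH3 equatorial) | CC1(C)OB(OC1(C)C)[C@@H]1CC[C@](C)(O)[C@H](Br)C1
F3 | step 9 | O-triethylsilyl ether of F2 | CC1(C)OB(OC1(C)C)[C@@H]1CC[C@](C)(O[Si](CC)(CC)CC)[C@H](Br)C1
F4 | step 9 | (1S,2S,3R,4S)-3-(2-bromoallyl)-1-methyl-4-isopropenylcyclohexane-1,2-diol | C=C(Br)C[C@@H]1[C@@H](C(=C)C)CC[C@](C)(O)[C@H]1O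
F5 | step 9 | bis(triethylsilyl) ether of F4 | C=C(Br)C[C@@H]1[C@@H](C(=C)C)CC[C@](C)(O[Si](CC)(CC)CC)[C@H]1O[Si](CC)(CC)CC
F6 | step 9 | tris(triethylsilyl) ether of 16 | C=C(C[C@@H]1[C@@H](C(=C)C)CC[C@](C)(O[Si](CC)(CC)CC)[C@H]1O[Si](CC)(CC)CC)[C@@H]1CC[C@](C)(O[Si](CC)(CC)CC)[C@H](Br)C1
F7 | step 3 | (1S,4S,6S)-carvone oxide | C1[C@@H](C(=C)C)C[C@@H]2O[C@]2(C)C1=O
F8 | step 3 | (1S,2R,4S)-1-methyl-4-(prop-1-en-2-yl)cyclohexane-1,2-diol | C1[C@@H](C(=C)C)CC[C@](C)(O)[C@@H]1O
F9 | step 3 | (2S,5S)-2-hydroxy-2-methyl-5-(prop-1-en-2-yl)cyclohexan-1-one | C1[C@@H](C(=C)C)CC[C@](C)(O)C1=O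
F10 | step 5 | 1-phenylethylammonium (1S,3R,4S)-3-bromo-4-hydroxy-4-methylcyclohexane-1-carboxylate (configuration of the amine not encoded in the SMILES) | CC([NH3+])c1ccccc1.[O-]C(=O)[C@H]1CC[C@](C)(O)[C@H](Br)C1
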